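## Conventions and assumption

- Locants are germacrane-type labels used only to name atoms: C6 = lactone carbinol carbon; C7 = carbon bearing the acrylate carbon C11 (C12 = carbonyl, C13 = methylene); C8 = angeloyloxy carbon; C9 = CH2; C10 = tertiary carbinol carbon (C14 = its methyl); C1/C2 = oxirane carbons (C1 next to C10); C3 = acetoxy carbon; C4=C5 = ring olefin (C15 = methyl on C4). Ring A = ten-membered carbocycle, ring B = lactone, ring C = oxirane. The same locants are kept for the cyclohexane intermediates. With these locants the target is (1R,2R,3R,6S,7S,8R,10R).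
- Assumption: racemic 3,4-epoxycyclohexene (1) is taken as a commercial material; if not, it is one peracid epoxidation away from cyclohexa-1,3-diene.

## Analysis of the target

The target 31 is a germacranolide: a ten-membered carbocycle (ring A, C1–C10) with a trans-fused α-methylene-γ-butyrolactone (ring B, through C6 and C7) and a cis-oxirane (ring C, C1–C2). Ring A holds one olefin, the E-trisubstituted C4=C5, and seven stereocentres. These fall into two groups: C6/C7/C8, where O6 and O8 are cis to each other and both trans to the C7 side chain, and C10/C1/C2/C3, where the C3 acetoxy group is cis to the oxirane oxygen while the C10 hydroxyl is trans to it. Sensitive groups are the exocyclic C11=C13 Michael acceptor, the angelate on O8 (isomerises to the tiglate with base or nucleophiles), the allylic acetate, the oxirane next to a tertiary alcohol, and the strained E-olefin of the medium ring. The hard problems are the ten-membered ring with its E-olefin beside C6, the four contiguous oxygenated carbons C10–C1–C2–C3 with no rigid scaffold, and three secondary oxygens (O3, O6, O8) that must be acylated in three different ways. The feature this route exploits: C10 and the olefinic carbon C5 lie 1,6 across ring A, C4=C5 is δ,ε to C10, and C1–C2 between them is at the oxidation level of an enone. This is the retron of an acetylenic oxy-Cope ring expansion of the six-membered ring C5–C6–C7–C8–C9–C10, with C2–C3 formed and C5–C10 broken. In that cyclohexane the substituents on C6, C7 and C8 are all-trans and therefore all-equatorial, so the stereotriad becomes a well-defined conformational problem.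

## Retrosynthetic reasoning

**31 ⇒ 30 (ring B).** The C12–O6 and C12–C11 bonds are cut together: both come from one carbonylative lactonisation of the homopropargylic alcohol 30 (free C6–OH, C7 ethynyl group). The cut is made here because the Michael acceptor then appears only in the last step and a silyl alkyne survives everything before it. The forward reaction must choose O6 over O8, which is why O8 and O3 are already acylated in 30.

**30 ⇒ 29 ⇒ 28 ⇒ 27 ⇒ 25 ⇒ 24 (esters and C3).** The two ester C–O bonds are cut separately, and C3 is taken back to the enone 25. A chemoselective allylic oxidation of diol 24 tells O3 from O8 without a protecting-group step, and hydride reduction of 25 from the ring periphery sets the C3 configuration of the target. This detour is accepted because C3 in 24 is deliberately epimeric: it is used as a relay stereocentre.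

**23 ⇒ 21 ⇒ 20 (C10).** The C10–O bond is cut (hydration of the exocyclic methylene of 21), not the C10–C14 bond. A reagent can reach C10 only from outside ring A, so the atom that arrives last ends up anti to C2; in the target that atom is oxygen, so the methyl carbon must be in place first, as the CH2 of 21 made from ketone 20.

**20 ⇒ 19 (ring C).** The oxirane is cut to the Z-enone 19. A nucleophilic epoxidation touches only the enone, and its face is fixed by the neighbouring C3 ether, which sits on the outer face of the enone when H-3 lies in the enone plane.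

**19 ⇒ 17 (key disconnection).** C2–C3 is cut and C5–C10 is reconnected. Ring A, the E-olefin C4=C5, the Z-enone C1=C2–C10=O and the C3 stereocentre then all come from one [3,3] shift of the cyclohexanol 17, whose stereocentres are all equatorial. The forward reaction must run through a chair-like transition state from the trans-diequatorial ethynyl/alkenyl arrangement.

**17 ⇒ 16 ⇒ 14 ⇒ 13 ⇒ 11 (the two π-partners).** C10–C1 is cut to ketone 16; the acetylide must enter equatorially. The enol ether of 14 is cut at C3–O and C4–C15: syn carbometalation of the terminal alkyne of 11, iodination and C–O coupling give the E geometry that the relay needs.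

**11 ⇒ 10 ⇒ 9 ⇒ 8 ⇒ 7 ⇒ 6 ⇒ 5 ⇒ 4 ⇒ 1 + 2 (the cyclohexane).** C5–C4 and C7–C11 are both cut to epoxides opened trans by acetylides. O6 comes from an epoxide-to-allylic-alcohol transposition that also moves the olefin to where the second epoxide is needed. The absolute configuration comes from an enzymatic resolution of acetate 4. C5 is α to the future ketone, so only its trans relation to O10 matters in 11.

## Alternatives that were turned down

Alternative 1: Cut C6–C7 and the lactone C–O bond, and close ring A and ring B together by an intramolecular Barbier/Nozaki–Hiyama–Kishi allylation of the seco aldehyde–allylic bromide A1 (CrCl2, or zinc or indium). This is the textbook germacranolide closure. It was turned down for three reasons. A1 must already carry C1, C2, C3, C8 and C10 with the oxirane and both esters, so the key step builds only the ring. The allylmetal derived from A1 has the C8 acyloxy group β to the metal-bearing C7 and can eliminate to a diene. The relation of the new C6/C7 pair to C8 would be decided by the conformation of a flexible ten-membered transition state, not by a local element.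

Alternative 2: Cut C1=C2 and close ring A by ring-closing metathesis of the lactone diene A2, for example with the second-generation Grubbs catalyst RuCl2(=CHPh)(H2IMes)(PCy3), then epoxidise. Both olefins of A2 are allylically oxygenated and one sits on the fully substituted carbinol carbon C10, so both are slow metathesis partners. The ring to be closed already contains an E-olefin, which favours oligomers. The Z geometry is not guaranteed, and the later epoxidation would face two competing directing oxygens. All seven stereocentres would have to be made in open-chain precursors, so no steps are saved.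

Alternative 3: Cut C5–C10 in the sense of a Grob (Wharton) fragmentation of the bicyclic hydroxy sulfonate A3, which would give the C10 ketone and the E-olefin C4=C5 stereospecifically. The leaving group would have to sit on the tertiary carbon C4; a tertiary sulfonate next to an allylic ether ionises and eliminates before it can be used. A hydroazulene variant that avoids this needs a still harder bicycle. A3 carries all the stereocentres of the cyclohexane route plus two more ring-fusion centres, and the C1–C3 end game would be unchanged.

Key step: step 13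

## Synthesis

Step 1
Reactants: 1 racemic 3,4-epoxycyclohexene; 2 (triisopropylsilyl)acetylene
Product: 4 racemic trans-2-[(triisopropylsilyl)ethynyl]cyclohex-3-en-1-yl acetate, via racemic aluminium alkoxide 3 (not isolated)
Conditions: 2, n-BuLi, toluene, 0 °C; Et2AlCl, 0 °C; then 1, 0 °C → rt; then AcCl, 0 °C → rt
Reagents that add atoms: acetyl chloride CC(=O)Cl
Why: Alkynylalane opening of a vinyl epoxide: the alane attacks the allylic carbon (C7) with inversion, so the alkynyl group and O8 are trans; the aluminium alkoxide is acetylated in the same flask to give the ester for the resolution.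

Step 2
Reactants: 4 racemic trans-2-[(triisopropylsilyl)ethynyl]cyclohex-3-en-1-yl acetate
Product: 5 (1R,2S)-2-[(triisopropylsilyl)ethynyl]cyclohex-3-en-1-ol
Conditions: lipase from Burkholderia cepacia (Amano PS), pH 7 phosphate buffer/MTBE, 30 °C, stopped near 50 % conversion
Reagents that add atoms: none
Why: Enzymatic kinetic resolution by ester hydrolysis: lipases cleave the (R)-configured ester of trans-2-substituted cyclohexanols (Kazlauskas rule), which should release 5 and leave the (1S,2R)-acetate; this sets the absolute configuration at C8 and C7 for the whole route.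

Step 3
Reactants: 5 (1R,2S)-2-[(triisopropylsilyl)ethynyl]cyclohex-3-en-1-ol
Product: 6 C5–C6 epoxy alcohol (oxirane cis to C8–OH and trans to the C7 alkynyl group)
Conditions: VO(acac)2 (5 mol %), t-BuOOH, CH2Cl2, 0 °C → rt
Reagents that add atoms: tert-butyl hydroperoxide CC(C)(C)OO
Why: Hydroxyl-directed epoxidation of a homoallylic cyclohexenol: the vanadium-bound peroxide is delivered syn to C8–OH, which is also the face anti to the allylic alkynyl group.

Step 4
Reactants: 6 C5–C6 epoxy alcohol
Product: 7 C8 4-methoxybenzyl (PMB) ether of 6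
Conditions: NaH, 4-methoxybenzyl chloride, Bu4NI (cat.), THF/DMF, 0 °C → rt
Reagents that add atoms: 4-methoxybenzyl chloride COc1ccc(CCl)cc1
Why: Williamson etherification; the PMB group on O8 should last until step 17 and then leave under neutral oxidative conditions.

Step 5
Reactants: 7 C8 PMB ether epoxide
Product: 8 allylic alcohol (C6–OH cis to C8–OPMB and trans to the alkynyl group; C5=C10 olefin)
Conditions: diethylaluminium 2,2,6,6-tetramethylpiperidide, Et2Al(TMP) (from lithium 2,2,6,6-tetramethylpiperidide + Et2AlCl), toluene, 0 °C; aq. potassium sodium tartrate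
Reagents that add atoms: none
Why: Aluminium-amide isomerisation of an epoxide to an allylic alcohol: the amide binds the oxirane oxygen and removes a syn β-hydrogen through a cyclic transition state, preferring the secondary C10–H over the tertiary C7–H, so the oxygen stays on C6 with its configuration and the olefin moves to C5=C10.

Step 6
Reactants: 8 allylic alcohol
Product: 9 C6 tert-butyldimethylsilyl (TBS) ether of 8
Conditions: TBSCl, imidazole, DMF, rt
Reagents that add atoms: tert-butyldimethylsilyl chloride CC(C)(C)[Si](C)(C)Cl
Why: Silylation; the bulky allylic silyl ether directs the next epoxidation and keeps O6 distinct from O8 to the end.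

Step 7
Reactants: 9 C6 TBS ether
Product: 10 C5–C10 epoxide (oxirane trans to C6–OTBS)
Conditions: mCPBA, NaHCO3, CH2Cl2, 0 °C
Reagents that add atoms: 3-chloroperoxybenzoic acid OOC(=O)c1cccc(Cl)c1
Why: Prilezhaev epoxidation anti to the allylic silyloxy group; the silyl alkyne is inert to the peracid.

Step 8
Reactants: 10 C5–C10 epoxide
Product: 11 C5-ethynyl C10-alcohol (ethynyl cis to C6–OTBS; C10–OH trans to the ethynyl group)
Conditions: HC≡CLi·H2NCH2CH2NH2, DMSO, rt → 40 °C; H2O
Reagents that add atoms: lithium acetylide–ethylenediamine complex [Li+].[C-]#C.NCCN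
Why: SN2 epoxide opening under the Fürst–Plattner rule: with OTBS, alkynyl and OPMB equatorial, only attack at C5 gives the trans-diaxial product (attack at C10 would need the all-axial chair), so carbon should enter at C5 and oxygen stay on C10; the C5 configuration is corrected in step 11.

Step 9
Reactants: 11 C5-ethynyl C10-alcohol
Product: 13 (E)-vinyl iodide (C5–C4(CH3)=C3H–I; iodine trans to C5), via alkenylalane 12 (not isolated)
Conditions: AlMe3 (3.5 equiv), Cp2ZrCl2 (0.5 equiv), CH2Cl2, 0 °C → rt; then I2, THF, −30 → 0 °C; aq. potassium sodium tartrate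
Reagents that add atoms: trimethylaluminium C[Al](C)C; iodine II
Why: Negishi carboalumination: syn addition of methyl and aluminium across the terminal alkyne (methyl to C4) and iodinolysis with retention give the E-iodide; the hindered silyl alkyne should not react, and the trans-diaxial C10 alkoxide cannot chelate the alane, so no anti-isomerisation is expected.

Step 10
Reactants: 13 (E)-vinyl iodide
Product: 14 (E)-PMB enol ether (C5–C4(CH3)=C3H–OPMB) with free C10–OH
Conditions: CuI (10 mol %), 3,4,7,8-tetramethyl-1,10-phenanthroline (20 mol %), Cs2CO3, 4-methoxybenzyl alcohol (2 equiv), toluene, 80 °C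
Reagents that add atoms: 4-methoxybenzyl alcohol COc1ccc(CO)cc1
Why: Copper-catalysed Ullmann-type C–O coupling of a vinyl iodide with a primary alcohol, which proceeds with retention of olefin geometry; the hindered C10 alcohol should not compete and cannot cyclise onto an iodide that is trans to C5.

Step 11
Reactants: 14 (E)-PMB enol ether alcohol
Product: 16 trans-ketone (C10 ketone; C5 alkenyl trans to C6–OTBS; all four substituents equatorial), via cis-ketone 15 (not isolated)
Conditions: Dess–Martin periodinane, NaHCO3, CH2Cl2, 0 °C → rt; then DBU (0.1 equiv), CH2Cl2, 0 °C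
Reagents that add atoms: none
Why: Dess–Martin oxidation followed by base-mediated α-epimerisation: the C5 alkenyl group should move from the axial position in 15 to the equatorial one in 16 (thermodynamic control); catalytic base at 0 °C is chosen to avoid moving the enol ether double bond into conjugation.

Step 12
Reactants: 16 trans-ketone
Product: 17 tertiary propargylic alcohol (C10 ethynyl equatorial and trans to the C5 alkenyl group; C10–OH axial)
Conditions: HC≡CMgBr + ClTi(OiPr)3, THF, −78 → 0 °C; then 16, −40 °C → rt; aq. NH4Cl
Reagents that add atoms: ethynylmagnesium bromide C#C[Mg]Br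
Why: 1,2-Addition of an alkynyltitanium triisopropoxide: this bulky, non-basic reagent should favour equatorial attack on the cyclohexanone (unlike lithium or magnesium acetylides) and should neither enolise the β,γ-unsaturated ketone nor eliminate the β-silyloxy group; equatorial entry gives the trans-diequatorial ethynyl/alkenyl pair that step 13 needs.

Step 13
Reactants: 17 tertiary propargylic alcohol
Product: 19 ring A dienone (C10 ketone; Z-C1=C2; C3–OPMB epimeric to the target; E-C4=C5), via potassium allenolate 18 (not isolated)
Conditions: KN(SiMe3)2 (1.1 equiv), 18-crown-6 (1.2 equiv), THF, −20 °C → rt; then AcOH, THF, −78 °C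
Reagents that add atoms: none
Why: Anionic acetylenic oxy-Cope rearrangement (alkoxide-accelerated [3,3] shift) of the 5-en-1-yn-3-ol unit C2≡C1–C10(O−)–C5–C4=C3; the closest precedent is the KH/18-crown-6 ring expansion of trans-1,2-dialkenylcyclohexanols to (E)-cyclodec-5-enones and its alkynyl-carbinol variant, which ends in an allenolate. Ring A is not closed end to end: it arises by a four-atom ring expansion, the C5–C10 bond breaking as C2–C3 forms through a chair-like six-centre transition state. Because the ethynyl and alkenyl groups are trans-diequatorial, C6 and C9 are pseudo-equatorial in that chair, which fixes the E geometry of C4=C5. C3 is created by 1,3-chirality transfer from C5: the C5 configuration dictates which face of C3=C4 turns towards C2, and the E-enol ether keeps OPMB pseudo-equatorial, giving the C3 configuration shown (deliberately epimeric to the target). Intermediate 18 is a cyclic allenolate; acetic acid should protonate C1 on the side of H-2, that is from outside the ring, so C1=C2 is Z. The selectivities needed are rearrangement over alkoxide fragmentation (helped by the crown ether, low temperature and the pre-set gauche arrangement) and C- over O-protonation (any allenol tautomerises to 19). The potassium alkoxide, not the acetylide, is expected to be the resting anion, and the silyl alkyne, ethers and enol ether are inert to the base.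

Step 14
Reactants: 19 ring A dienone
Product: 20 cis-C1–C2 epoxy ketone (oxirane with the configuration of the target)
Conditions: t-BuOOH, n-BuLi (→ t-BuOOLi), THF, −78 → −20 °C
Reagents that add atoms: tert-butyl hydroperoxide CC(C)(C)OO
Why: Weitz–Scheffer nucleophilic epoxidation: A(1,3) strain across the Z-enone holds H-3 in the enone plane, so C3–OPMB lies on the outer face and the ring (C4, C9) covers the other; the lithium peroxide, held by the C3 ether oxygen, should add to C2 on the open face and the enolate close without C1–C2 rotation; the isolated C4=C5 and the silyl alkyne do not react with a nucleophilic oxidant.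

Step 15
Reactants: 20 cis-C1–C2 epoxy ketone
Product: 21 C10 exocyclic methylene (C14H2) vinyl epoxide
Conditions: Ph3PCH3Br, KN(SiMe3)2, THF, 0 °C (→ Ph3P=CH2); then 20, −78 → 0 °C
Reagents that add atoms: methyltriphenylphosphonium bromide C[P+](c1ccccc1)(c1ccccc1)c1ccccc1.[Br-]
Why: Wittig methylenation at low temperature, where addition to the ketone should outrun enolisation at C9 (which would eliminate O8); C14 is brought in as CH2 because a methyl nucleophile would attack C10 from the periphery and leave the hydroxyl on the oxirane side (the C10 epimer).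

Step 16
Reactants: 21 C10 exocyclic methylene vinyl epoxide
Product: 23 C10 tertiary alcohol (C14 methyl; target configuration at C10, C1, C2), via organomercurial 22 (not isolated)
Conditions: Hg(OAc)2, THF/H2O (1:1), 0 °C; then NaBH4, 3 M NaOH, 0 °C
Reagents that add atoms: water O
Why: Oxymercuration–demercuration (Markovnikov hydration): the 1,1-disubstituted C10=C14 should react much faster with divalent mercury than the hindered trisubstituted C4=C5 or the silyl alkyne; C9 is tucked under the ring, so water should attack C10 from the periphery (anti to C2), placing OH trans to the oxirane oxygen and the methyl on the oxirane side.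

Step 17
Reactants: 23 C10 tertiary alcohol
Product: 24 C3,C8,C10 triol (C3 epimeric to the target)
Conditions: DDQ (2.5 equiv), CH2Cl2/pH 7 phosphate buffer (10:1), 0 °C → rt
Reagents that add atoms: none
Why: Oxidative cleavage of both PMB ethers under neutral conditions; TBS ether, silyl alkyne, oxirane and tertiary alcohol should survive, and water suppresses anisylidene acetal formation between O8 and O10.

Step 18
Reactants: 24 C3,C8,C10 triol
Product: 25 C3 enone (C3 ketone conjugated with C4=C5; free C8–OH and C10–OH)
Conditions: MnO2 (activated, 20 equiv), CH2Cl2, rt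
Reagents that add atoms: none
Why: MnO2 oxidises only the allylic C3 alcohol (C8–OH is saturated, C10–OH tertiary); this erases the relay stereocentre and tells O3 from O8 without a protecting-group step.

Step 19
Reactants: 25 C3 enone; 26 angelic acid
Product: 27 C8 angelate of 25
Conditions: 26, 2,4,6-trichlorobenzoyl chloride, Et3N, toluene, rt; then 25, toluene, 80 °C
Reagents that add atoms: none
Why: Yamaguchi esterification through the mixed anhydride without DMAP, the usual way to make angelates without Z→E isomerisation; only the secondary C8–OH can react (C10–OH is tertiary).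

Step 20
Reactants: 27 C8 angelate
Product: 28 C3 alcohol with the C3 configuration of the target
Conditions: NaBH4, CeCl3·7H2O, MeOH, −78 °C
Reagents that add atoms: none
Why: Luche 1,2-reduction: hydride should reach the C3 carbonyl from the periphery of ring A while cerium bridges the ketone and oxirane oxygens (chelate model for α,β-epoxy ketones), both leading to the alcohol cis to the oxirane; the angelate and C4=C5 are not reduced at −78 °C.

Step 21
Reactants: 28 C3 alcohol
Product: 29 C3 acetate
Conditions: Ac2O, pyridine, DMAP (cat.), CH2Cl2, 0 °C → rt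
Reagents that add atoms: acetic anhydride CC(=O)OC(C)=O
Why: Acetylation of the only free secondary alcohol; the tertiary C10–OH does not react under these conditions.

Step 22
Reactants: 29 C3 acetate
Product: 30 seco-lactone (free C6–OH and free C7 ethynyl group)
Conditions: Bu4NF (3 equiv), AcOH (1.5 equiv), THF, 0 °C → rt
Reagents that add atoms: none
Why: Fluoride desilylation removes the TBS ether on O6 and the silyl group of the alkyne in one operation; acetic acid buffers the fluoride so that acyl migration from O8 to O6 and angelate isomerisation are avoided.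

Step 23
Reactants: 30 seco-lactone
Product: 31 target germacranolide (CNP0155556.1)
Conditions: PdCl2 (10 mol %), thiourea (20 mol %), CO (1 atm), acetone, 50 °C
Reagents that add atoms: carbon monoxide [C-]#[O+]
Why: Palladium-catalysed cyclocarbonylation of a homopropargylic alcohol: divalent palladium forms an alkoxycarbonyl complex from O6 and CO, the alkyne inserts syn (C12 bonds to C11) and the vinylpalladium is protonated, closing ring B with the exocyclic C11=C13; the trans relation of O6 and C7 is already set, O3 and O8 are acylated and the tertiary C10–OH cannot reach the alkyne.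

## Compound list

1 | racemic 3,4-epoxycyclohexene (7-oxabicyclo[4.1.0]hept-2-ene; the enantiomer leading to 5 is drawn) | C1=C[C@@H]2O[C@@H]2CC1 | starting material
2 | (triisopropylsilyl)acetylene | C#C[Si](C(C)C)(C(C)C)C(C)C | starting material
3 | racemic diethylaluminium trans-2-[(triisopropylsilyl)ethynyl]cyclohex-3-en-1-olate (one enantiomer drawn) | CC[Al](CC)O[C@@H]1CCC=C[C@H]1C#C[Si](C(C)C)(C(C)C)C(C)C | intermediate
4 | racemic trans-2-[(triisopropylsilyl)ethynyl]cyclohex-3-en-1-yl acetate (one enantiomer drawn) | CC(=O)O[C@@H]1CCC=C[C@H]1C#C[Si](C(C)C)(C(C)C)C(C)C | intermediate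
5 | (1R,2S)-2-[(triisopropylsilyl)ethynyl]cyclohex-3-en-1-ol (C8 carbinol, C7 alkynyl, C5=C6 olefin) | O[C@@H]1CCC=C[C@H]1C#C[Si](C(C)C)(C(C)C)C(C)C | intermediate
6 | C5–C6 epoxy alcohol, oxirane cis to C8–OH and trans to the C7 alkynyl group | O[C@@H]1CC[C@@H]2O[C@@H]2[C@H]1C#C[Si](C(C)C)(C(C)C)C(C)C | intermediate
7 | C8 PMB ether of 6 | COc1ccc(CO[C@@H]2CC[C@@H]3O[C@@H]3[C@H]2C#C[Si](C(C)C)(C(C)C)C(C)C)cc1 | intermediate
8 | allylic alcohol: C6–OH cis to C8–OPMB and trans to the alkynyl group, C5=C10 olefin | COc1ccc(CO[C@@H]2CC=C[C@H](O)[C@H]2C#C[Si](C(C)C)(C(C)C)C(C)C)cc1 | intermediate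
9 | C6 TBS ether of 8 | COc1ccc(CO[C@@H]2CC=C[C@H](O[Si](C)(C)C(C)(C)C)[C@H]2C#C[Si](C(C)C)(C(C)C)C(C)C)cc1 | intermediate
10 | C5–C10 epoxide of 9, oxirane trans to C6–OTBS | COc1ccc(CO[C@@H]2C[C@H]3O[C@H]3[C@H](O[Si](C)(C)C(C)(C)C)[C@H]2C#C[Si](C(C)C)(C(C)C)C(C)C)cc1 | intermediate
11 | C5-ethynyl C10-alcohol: ethynyl cis to C6–OTBS, C10–OH trans to the ethynyl group | COc1ccc(CO[C@@H]2C[C@@H](O)[C@H](C#C)[C@H](O[Si](C)(C)C(C)(C)C)[C@H]2C#C[Si](C(C)C)(C(C)C)C(C)C)cc1 | intermediate
12 | carboalumination adduct: (E)-C3 dimethylalanyl alkene and C10 dimethylaluminium alkoxide | COc1ccc(CO[C@@H]2C[C@@H](O[Al](C)C)[C@H](/C(C)=C/[Al](C)C)[C@H](O[Si](C)(C)C(C)(C)C)[C@H]2C#C[Si](C(C)C)(C(C)C)C(C)C)cc1 | intermediate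
13 | (E)-vinyl iodide: C5–C4(CH3)=C3H–I, iodine trans to C5 | COc1ccc(CO[C@@H]2C[C@@H](O)[C@H](/C(C)=C/I)[C@H](O[Si](C)(C)C(C)(C)C)[C@H]2C#C[Si](C(C)C)(C(C)C)C(C)C)cc1 | intermediate
14 | (E)-PMB enol ether: C5–C4(CH3)=C3H–OPMB, free C10–OH | COc1ccc(CO[C@@H]2C[C@@H](O)[C@H](/C(C)=C/OCc3ccc(OC)cc3)[C@H](O[Si](C)(C)C(C)(C)C)[C@H]2C#C[Si](C(C)C)(C(C)C)C(C)C)cc1 | intermediate
15 | cis-ketone: C10 ketone, C5 alkenyl cis to C6–OTBS (axial) | COc1ccc(CO[C@@H]2CC(=O)[C@H](/C(C)=C/OCc3ccc(OC)cc3)[C@H](O[Si](C)(C)C(C)(C)C)[C@H]2C#C[Si](C(C)C)(C(C)C)C(C)C)cc1 | intermediate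
16 | trans-ketone: C10 ketone, C5 alkenyl trans to C6–OTBS, all substituents equatorial | COc1ccc(CO[C@@H]2CC(=O)[C@@H](/C(C)=C/OCc3ccc(OC)cc3)[C@H](O[Si](C)(C)C(C)(C)C)[C@H]2C#C[Si](C(C)C)(C(C)C)C(C)C)cc1 | intermediate
17 | tertiary propargylic alcohol: C10 ethynyl trans to the C5 alkenyl group (both equatorial), C10–OH axial | COc1ccc(CO[C@@H]2C[C@](O)(C#C)[C@@H](/C(C)=C/OCc3ccc(OC)cc3)[C@H](O[Si](C)(C)C(C)(C)C)[C@H]2C#C[Si](C(C)C)(C(C)C)C(C)C)cc1 | intermediate
18 | potassium allenolate of ring A: C10(OK)=C1=C2, new C2–C3 bond, E-C4=C5 | [K+].[O-]C1=C=C[C@@H](OCc2ccc(OC)cc2)/C(C)=C/[C@H](O[Si](C)(C)C(C)(C)C)[C@@H](C#C[Si](C(C)C)(C(C)C)C(C)C)[C@H](OCc2ccc(OC)cc2)C1 | intermediate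
19 | ring A dienone: C10 ketone, Z-C1=C2, C3–OPMB (epimeric to the target), E-C4=C5, C6–OTBS, C7 silylethynyl, C8–OPMB | O=C1/C=C\[C@@H](OCc2ccc(OC)cc2)/C(C)=C/[C@H](O[Si](C)(C)C(C)(C)C)[C@@H](C#C[Si](C(C)C)(C(C)C)C(C)C)[C@H](OCc2ccc(OC)cc2)C1 | intermediate
20 | cis-C1–C2 epoxy ketone | O=C1[C@@H]2O[C@@H]2[C@@H](OCc3ccc(OC)cc3)/C(C)=C/[C@H](O[Si](C)(C)C(C)(C)C)[C@@H](C#C[Si](C(C)C)(C(C)C)C(C)C)[C@H](OCc3ccc(OC)cc3)C1 | intermediate
21 | C10 exocyclic methylene (C14H2) vinyl epoxide | C=C1[C@@H]2O[C@@H]2[C@@H](OCc3ccc(OC)cc3)/C(C)=C/[C@H](O[Si](C)(C)C(C)(C)C)[C@@H](C#C[Si](C(C)C)(C(C)C)C(C)C)[C@H](OCc3ccc(OC)cc3)C1 | intermediate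
22 | C14 acetoxymercurio C10 tertiary alcohol | CC(=O)O[Hg]C[C@]1(O)[C@@H]2O[C@@H]2[C@@H](OCc3ccc(OC)cc3)/C(C)=C/[C@H](O[Si](C)(C)C(C)(C)C)[C@@H](C#C[Si](C(C)C)(C(C)C)C(C)C)[C@H](OCc3ccc(OC)cc3)C1 | intermediate
23 | C10 tertiary alcohol with C14 methyl (target configuration at C10, C1, C2) | C[C@]1(O)[C@@H]2O[C@@H]2[C@@H](OCc3ccc(OC)cc3)/C(C)=C/[C@H](O[Si](C)(C)C(C)(C)C)[C@@H](C#C[Si](C(C)C)(C(C)C)C(C)C)[C@H](OCc3ccc(OC)cc3)C1 | intermediate
24 | C3,C8,C10 triol (C3 epimeric to the target) | C[C@]1(O)[C@@H]2O[C@@H]2[C@@H](O)/C(C)=C/[C@H](O[Si](C)(C)C(C)(C)C)[C@@H](C#C[Si](C(C)C)(C(C)C)C(C)C)[C@H](O)C1 | intermediate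
25 | C3 enone with free C8–OH and C10–OH | C[C@]1(O)[C@@H]2O[C@@H]2C(=O)/C(C)=C/[C@H](O[Si](C)(C)C(C)(C)C)[C@@H](C#C[Si](C(C)C)(C(C)C)C(C)C)[C@H](O)C1 | intermediate
26 | angelic acid, (Z)-2-methylbut-2-enoic acid | C/C=C(/C)C(=O)O | starting material
27 | C8 angelate of 25 | C[C@]1(O)[C@@H]2O[C@@H]2C(=O)/C(C)=C/[C@H](O[Si](C)(C)C(C)(C)C)[C@@H](C#C[Si](C(C)C)(C(C)C)C(C)C)[C@H](OC(=O)/C(C)=C\C)C1 | intermediate
28 | C3 alcohol with the target C3 configuration | C[C@]1(O)[C@@H]2O[C@@H]2[C@H](O)/C(C)=C/[C@H](O[Si](C)(C)C(C)(C)C)[C@@H](C#C[Si](C(C)C)(C(C)C)C(C)C)[C@H](OC(=O)/C(C)=C\C)C1 | intermediate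
29 | C3 acetate | C[C@]1(O)[C@@H]2O[C@@H]2[C@H](OC(C)=O)/C(C)=C/[C@H](O[Si](C)(C)C(C)(C)C)[C@@H](C#C[Si](C(C)C)(C(C)C)C(C)C)[C@H](OC(=O)/C(C)=C\C)C1 | intermediate
30 | seco-lactone: free C6–OH and C7 ethynyl group | C[C@]1(O)[C@@H]2O[C@@H]2[C@H](OC(C)=O)/C(C)=C/[C@H](O)[C@@H](C#C)[C@H](OC(=O)/C(C)=C\C)C1 | intermediate
31 | target germacranolide CNP0155556.1, (1R,2R,3R,6S,7S,8R,10R) | C=C1C(=O)O[C@H]2/C=C(\C)[C@@H](OC(C)=O)[C@H]3O[C@H]3[C@](C)(O)C[C@@H](OC(=O)/C(C)=C\C)[C@H]12 | target

## Step count and least certain steps

Total: 23 steps. Longest linear sequence: 23 steps (1 → 31); the route is linear, with 2 and 26 as the other starting materials.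

**Step 13 (key step).** The most likely failure is alkoxide fragmentation (loss of acetylide back to 16, or cleavage to an ynone and an allyl anion) running faster than the [3,3] shift, because the ten-membered allenolate that also holds an E-olefin is strained. A second risk is leakage through a boat-like pathway, which would erode the C3 configuration and the olefin geometry. A third is double-bond migration when the enone is released. The fallback avoids the anion altogether. It sets out from 17, which is silylated (Me3SiOTf, 2,6-lutidine) to the C10 trimethylsilyl ether F1. F1 is heated (o-dichlorobenzene, 180 °C) for a neutral thermal acetylenic siloxy-Cope rearrangement to the trimethylsilyl allenyl ether F2. F2 is protodesilylated with buffered Bu4NF at −78 °C, which returns to the route at 19.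

**Step 12.** The risk is poor facial selectivity: axial entry of the small acetylide would give the cis carbinol, whose chair transition state leads to the Z-olefin at C4=C5. The fallback changes the nucleophile class and the way the enone is made. From 16, CH2=CHMgBr/CeCl3 (sp2 Grignard reagents attack 2-substituted cyclohexanones equatorially) should give the C10 vinyl carbinol F3. A classical anionic oxy-Cope rearrangement (KH, 18-crown-6) with a PhSeBr quench of the enolate gives the C1 phenylselanyl ketone F4. Oxidation with H2O2 and selenoxide syn-elimination returns to the route at 19.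

**Step 14.** The risk is competition between the two faces of the enone (chelated attack on the outer face against Felkin–Anh attack anti to the C3 ether), or bond rotation in the intermediate enolate giving a trans-oxirane. The fallback replaces nucleophilic by hydroxyl-directed epoxidation. From 19, Luche reduction (hydride from the periphery) gives the C10 allylic alcohol F5. VO(acac)2/t-BuOOH then epoxidises only the allylic C1=C2 on the face of the hydroxyl, giving the epoxy alcohol F6. Dess–Martin oxidation returns to the route at 20.

**Step 16.** The risks are mercuration of C4=C5 or of the anisyl rings, participation of the C3 ether oxygen in opening the mercurinium ion, and attack of water on the wrong face. The fallback delivers the oxygen by a different reaction from the same outer direction. From 21, OsO4 (cat.)/N-methylmorpholine N-oxide dihydroxylates the exocyclic olefin to the C10,C14 diol F7. I2/PPh3/imidazole converts the primary hydroxyl to the C14 iodide F8. Bu3SnH/AIBN reduces the iodide and returns to the route at 23.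

## Further compounds

F1 | step 13 | C10 trimethylsilyl ether of 17 | COc1ccc(CO[C@@H]2C[C@](O[Si](C)(C)C)(C#C)[C@@H](/C(C)=C/OCc3ccc(OC)cc3)[C@H](O[Si](C)(C)C(C)(C)C)[C@H]2C#C[Si](C(C)C)(C(C)C)C(C)C)cc1
F2 | step 13 | trimethylsilyl allenyl ether of ring A | C[Si](C)(C)OC1=C=C[C@@H](OCc2ccc(OC)cc2)/C(C)=C/[C@H](O[Si](C)(C)C(C)(C)C)[C@@H](C#C[Si](C(C)C)(C(C)C)C(C)C)[C@H](OCc2ccc(OC)cc2)C1
F3 | step 12 | C10 vinyl carbinol (vinyl analogue of 17) | COc1ccc(CO[C@@H]2C[C@](O)(C=C)[C@@H](/C(C)=C/OCc3ccc(OC)cc3)[C@H](O[Si](C)(C)C(C)(C)C)[C@H]2C#C[Si](C(C)C)(C(C)C)C(C)C)cc1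
F4 | step 12 | C1 phenylselanyl ketone of ring A | O=C1[C@H]([Se]c2ccccc2)C[C@@H](OCc2ccc(OC)cc2)/C(C)=C/[C@H](O[Si](C)(C)C(C)(C)C)[C@@H](C#C[Si](C(C)C)(C(C)C)C(C)C)[C@H](OCc2ccc(OC)cc2)C1
F5 | step 14 | C10 allylic alcohol from 19 | O[C@@H]1/C=C\[C@@H](OCc2ccc(OC)cc2)/C(C)=C/[C@H](O[Si](C)(C)C(C)(C)C)[C@@H](C#C[Si](C(C)C)(C(C)C)C(C)C)[C@H](OCc2ccc(OC)cc2)C1
F6 | step 14 | C1–C2 epoxy C10 alcohol | O[C@@H]1[C@@H]2O[C@@H]2[C@@H](OCc3ccc(OC)cc3)/C(C)=C/[C@H](O[Si](C)(C)C(C)(C)C)[C@@H](C#C[Si](C(C)C)(C(C)C)C(C)C)[C@H](OCc3ccc(OC)cc3)C1
F7 | step 16 | C10,C14 diol | OC[C@]1(O)[C@@H]2O[C@@H]2[C@@H](OCc3ccc(OC)cc3)/C(C)=C/[C@H](O[Si](C)(C)C(C)(C)C)[C@@H](C#C[Si](C(C)C)(C(C)C)C(C)C)[C@H](OCc3ccc(OC)cc3)C1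
F8 | step 16 | C14 iodide | IC[C@]1(O)[C@@H]2O[C@@H]2[C@@H](OCc3ccc(OC)cc3)/C(C)=C/[C@H](O[Si](C)(C)C(C)(C)C)[C@@H](C#C[Si](C(C)C)(C(C)C)C(C)C)[C@H](OCc3ccc(OC)cc3)C1
A1 | alternative 1 | seco aldehyde–allylic bromide for the Barbier macrocyclisation | O=C/C=C(\C)[C@@H](OC(C)=O)[C@H]1O[C@H]1[C@](C)(O)C[C@@H](OC(=O)/C(C)=C\C)/C=C(\CBr)C(=O)OC
A2 | alternative 2 | lactone diene for ring-closing metathesis at C1=C2 | C=C1C(=O)O[C@@H](/C=C(\C)[C@@H](OC(C)=O)C=C)[C@@H]1[C@H](OC(=O)/C(C)=C\C)C[C@@](C)(O)C=C
A3 | alternative 3 | bicyclic C10 alcohol with a tertiary C4 mesylate for the Grob fragmentation | O[C@@]12C=C[C@H](OCc3ccc(OC)cc3)[C@](C)(OS(C)(=O)=O)[C@H]1[C@H](O[Si](C)(C)C(C)(C)C)[C@@H](C#C[Si](C(C)C)(C(C)C)C(C)C)[C@H](OCc3ccc(OC)cc3)C2
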